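**Retrosynthetic overview**
1. The target is the C2-symmetric dimer of (S)-curcuphenol: two identical 2-(sec-alkyl)-5-methylphenol rings joined through the ring carbons para to each OH (C4–C4', each ortho to a ring methyl). This bond is cut last, as a dehydrogenative para–para phenol coupling of two molecules of one monomer.
2. Enabling feature: in each ring the free O–H on C1 is para to the coupling carbon C4, ortho-C2 is blocked by the sec-alkyl chain and ortho-C6 is wedged between OH and the C5 methyl, so phenol oxidation is steered to C4. The C5/C5' methyls flanking the new bond twist the biaryl and guard against over-oxidation.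
3. Monomer: the side chain is cut between C4' and C5' (primary alkyl iodide + isobutenyl Grignard). The benzylic stereocentre comes from Rh/(R)-BINAP conjugate arylation of ethyl crotonate with (2-methoxy-4-methylphenyl)boronic acid.
4. No ring is formed in the route: both benzene rings are bought with the boronic acid and are only transiently dearomatised and re-aromatised in the key step.

Key step: step 6

Assumption: the biaryl axis, flanked by only two methyl groups and two hydrogens, is taken as freely rotating at room temperature, so the two (S) side-chain centres are the only stereo-elements to control.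

**Step 1**
Reactants: 1 (2-methoxy-4-methylphenyl)boronic acid (2.5 equiv); 2 ethyl (E)-but-2-enoate
Product: 3 ethyl (S)-3-(2-methoxy-4-methylphenyl)butanoate
Conditions: Rh(acac)(C2H4)2 (3 mol%), (R)-BINAP (3.3 mol%), dioxane/H2O (10:1), 100 °C
Reagents that add atoms: none
Why: Rh(I)/BINAP-catalysed asymmetric conjugate addition of an arylboronic acid to an (E)-enoate (Hayashi–Miyaura reaction), in which the aryl–Rh/(R)-BINAP species should add to the enoate face that gives the (S)-benzylic centre (by the established facial model, to be confirmed by the sign of rotation of 8) and water protonates the rhodium enolate.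

**Step 2**
Reactants: 3 ethyl (S)-3-(2-methoxy-4-methylphenyl)butanoate
Product: 4 (S)-3-(2-methoxy-4-methylphenyl)butan-1-ol
Conditions: LiAlH4, THF, 0 °C; then H2O, aq. NaOH
Reagents that add atoms: none
Why: Standard hydride reduction of an ester to the primary alcohol; the β-stereocentre is not enolisable and should be untouched.

**Step 3**
Reactants: 4 (S)-3-(2-methoxy-4-methylphenyl)butan-1-ol
Product: 5 (S)-1-(4-iodobutan-2-yl)-2-methoxy-4-methylbenzene
Conditions: PPh3, imidazole, I2, CH2Cl2, 0 °C → rt
Reagents that add atoms: iodine, II
Why: Appel iodination of a primary alcohol under neutral conditions (SN2 at the primary carbon), remote from the stereocentre.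

**Step 4**
Reactants: 5 (S)-1-(4-iodobutan-2-yl)-2-methoxy-4-methylbenzene; 6 (2-methylprop-1-en-1-yl)magnesium bromide (2.5 equiv, 0.5 M in THF)
Product: 7 2-methoxy-4-methyl-1-[(2S)-6-methylhept-5-en-2-yl]benzene ((S)-curcuphenol methyl ether)
Conditions: CuI (10 mol%), THF, −30 → 0 °C
Reagents that add atoms: none
Why: Copper-catalysed C(sp3)–C(sp2) cross-coupling of an unhindered primary alkyl iodide with an alkenyl Grignard reagent (Kochi-type coupling), which delivers the trisubstituted alkene ready-made and does not touch the stereocentre.

**Step 5**
Reactants: 7 2-methoxy-4-methyl-1-[(2S)-6-methylhept-5-en-2-yl]benzene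
Product: 8 5-methyl-2-[(2S)-6-methylhept-5-en-2-yl]phenol ((S)-curcuphenol)
Conditions: NaSEt (5 equiv), DMF, 130 °C; then 1 M HCl
Reagents that add atoms: none
Why: Thiolate SN2 O-demethylation of an aryl methyl ether, chosen because it is non-acidic and should leave the acid-sensitive trisubstituted alkene and the benzylic stereocentre intact.

**Step 6**
Reactants: 8 5-methyl-2-[(2S)-6-methylhept-5-en-2-yl]phenol (two molecules)
Product: 10 2,2'-dimethyl-5,5'-bis[(2S)-6-methylhept-5-en-2-yl]-[1,1'-biphenyl]-4,4'-diol (target), via bis-dienone 9 (not isolated)
Conditions: [N,N'-bis(3,5-di-tert-butylsalicylidene)-1,2-cyclohexanediamine]Cr(III)Cl (10 mol%), O2 (1 atm), ClCH2CH2Cl, 60 °C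
Reagents that add atoms: none
Why: The Cr(III)–salen catalyst should be oxidised by O2 to a high-valent chromium phenoxide whose phenoxyl character places spin and electrophilicity at ring C4 (para to O); C4 of a second molecule of 8, its most nucleophilic unhindered position, attacks there to give the 4,4'-linked bis(cyclohexa-2,5-dienone) 9, and two keto–enol tautomerisations restore both benzene rings. The closest known reaction type is the catalytic aerobic oxidative homo-coupling of phenols, which is known to give para–para biphenols from 2,5-dialkylphenols of the thymol type. No ring is closed. The two sp3 carbons of 9 are transient and all their epimers converge on one product, the 2,2'-dimethylbiaryl axis is not configurationally stable, and the two (S) side-chain centres are not involved, so a single stereoisomer should result, with any minor enantiomer of 8 expected to end up mainly in the (R,S) diastereomer. The step needs para–para coupling over ortho and C–O coupling, and oxidation of the phenol before the alkene or the product: ortho-C2 is blocked by the sec-alkyl group, ortho-C6 is flanked by OH and CH3, the trisubstituted alkene is harder to oxidise than the phenol, and the methyls ortho to the new bond twist the biaryl and disfavour the planar diphenoquinone.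

**Compound list**
1 | (2-methoxy-4-methylphenyl)boronic acid | COc1cc(C)ccc1B(O)O | starting material
2 | ethyl (E)-but-2-enoate (ethyl crotonate) | C/C=C/C(=O)OCC | starting material
3 | ethyl (S)-3-(2-methoxy-4-methylphenyl)butanoate | CCOC(=O)C[C@H](C)c1ccc(C)cc1OC | intermediate
4 | (S)-3-(2-methoxy-4-methylphenyl)butan-1-ol | OCC[C@H](C)c1ccc(C)cc1OC | intermediate
5 | (S)-1-(4-iodobutan-2-yl)-2-methoxy-4-methylbenzene | ICC[C@H](C)c1ccc(C)cc1OC | intermediate
6 | (2-methylprop-1-en-1-yl)magnesium bromide | CC(C)=C[Mg]Br | starting material
7 | 2-methoxy-4-methyl-1-[(2S)-6-methylhept-5-en-2-yl]benzene | CC(C)=CCC[C@H](C)c1ccc(C)cc1OC | intermediate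
8 | 5-methyl-2-[(2S)-6-methylhept-5-en-2-yl]phenol, (S)-curcuphenol | CC(C)=CCC[C@H](C)c1ccc(C)cc1O | intermediate
9 | 2,2'-dimethyl-5,5'-bis[(2S)-6-methylhept-5-en-2-yl]-[1,1'-bi(cyclohexane)]-2,2',5,5'-tetraene-4,4'-dione (bis-dienone, epimers at the two ring sp3 carbons) | CC(C)=CCC[C@H](C)C1=CC(C2C=C([C@@H](C)CCC=C(C)C)C(=O)C=C2C)C(C)=CC1=O | intermediate
10 | 2,2'-dimethyl-5,5'-bis[(2S)-6-methylhept-5-en-2-yl]-[1,1'-biphenyl]-4,4'-diol | CC(C)=CCC[C@H](C)c1cc(-c2cc([C@@H](C)CCC=C(C)C)c(O)cc2C)c(C)cc1O | target

**Step count**
Total steps: 6. Longest linear sequence: 6 steps (1/2 → 3 → 4 → 5 → 7 → 8 → 10).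

**Steps most likely to fail**

Step 6. The phenoxyl intermediate may couple through the ortho carbon or through oxygen, giving regio-isomeric and ether-linked dimers. The electron-rich biphenol may be oxidised further to oligomers, and loss of the benzylic hydrogen through a quinone-methide pathway could erode the stereocentres. The fallback fixes the regiochemistry with a halogen and sets out from 5. Bromination para to the methoxy group (NBS, MeCN, 0 °C → rt), done before the alkene is present, should give (S)-1-bromo-5-(4-iodobutan-2-yl)-4-methoxy-2-methylbenzene F1. Copper-catalysed coupling with 6 as in step 4 (aryl bromide inert) should give 1-bromo-4-methoxy-2-methyl-5-[(2S)-6-methylhept-5-en-2-yl]benzene F2. Reductive Ni(0) homocoupling (Ni(cod)2, 2,2'-bipyridine, DMF/toluene, 60 °C) would then form the biaryl bond and give 4,4'-dimethoxy-2,2'-dimethyl-5,5'-bis[(2S)-6-methylhept-5-en-2-yl]-1,1'-biphenyl F3. Double O-demethylation with NaSEt in DMF at 130 °C, as in step 5, comes back to the route at 10.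

Step 1. Transmetalation of the ortho-substituted boronic acid may be slow, so that protodeboronation competes, and facial discrimination on the small crotonate may be incomplete. The fallback separates C–C bond formation from stereocontrol and sets out from 1 and 2. An oxidative Heck reaction (Pd(OAc)2, 2,9-dimethyl-1,10-phenanthroline, O2, DMF, 50 °C) should give ethyl (E)-3-(2-methoxy-4-methylphenyl)but-2-enoate F4, purified as the single E isomer. Copper hydride-catalysed asymmetric conjugate reduction (Cu(OAc)2·H2O, DTBM-SEGPHOS in the enantiomeric form that gives the (S)-ester, PMHS, t-BuOH, toluene) then sets the stereocentre by hydride delivery and comes back to the route at 3.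

Step 4. Coupling of the alkenyl Grignard reagent may be slow, so that halogen–metal exchange, reduction or elimination of the iodide take over. The fallback reverses the polarity and sets out from 5. Zinc insertion (Zn dust, LiCl, THF, 40 °C) should give (S)-[3-(2-methoxy-4-methylphenyl)butyl]zinc(II) iodide F5. Negishi coupling with commercial 1-bromo-2-methylprop-1-ene (Pd(OAc)2, SPhos, THF, rt) comes back to the route at 7.

**Further compounds**
F1 | step 6 | (S)-1-bromo-5-(4-iodobutan-2-yl)-4-methoxy-2-methylbenzene | ICC[C@H](C)c1cc(Br)c(C)cc1OC
F2 | step 6 | 1-bromo-4-methoxy-2-methyl-5-[(2S)-6-methylhept-5-en-2-yl]benzene | CC(C)=CCC[C@H](C)c1cc(Br)c(C)cc1OC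
F3 | step 6 | 4,4'-dimethoxy-2,2'-dimethyl-5,5'-bis[(2S)-6-methylhept-5-en-2-yl]-1,1'-biphenyl | CC(C)=CCC[C@H](C)c1cc(-c2cc([C@@H](C)CCC=C(C)C)c(OC)cc2C)c(C)cc1OC
F4 | step 1 | ethyl (E)-3-(2-methoxy-4-methylphenyl)but-2-enoate | CCOC(=O)/C=C(\C)c1ccc(C)cc1OC
F5 | step 4 | (S)-[3-(2-methoxy-4-methylphenyl)butyl]zinc(II) iodide | I[Zn]CC[C@H](C)c1ccc(C)cc1OC
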